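Prostanoid numbering is used throughout: C1 is the ester carbon, C7 the acetoxy carbon, C8–C12 the ring, C13–C20 the octenyl arm.

Remark on the chemistry: the cyclopentanone 24 is drawn as its diketo tautomer but should exist largely as an enol, so its C8 descriptor is nominal until step 14. Compounds 2 and 3 are also articles of commerce, and entering at 3 would shorten the longest linear sequence by two steps.

## Analysis of the target

The target 34 is a C20 methyl ester built on one carbocycle, a 2-bromocyclopent-2-enone (C8–C12), with a C1–C7 arm on C8 and an octenyl arm on C12. It has three stereocentres: the secondary allylic acetate C7 (S), the ring methine C8 (R) and the fully substituted tertiary carbinol C12 (S). C8 and C12 are adjacent, with the C7 arm on C8 cis to the C12 hydroxyl and trans to the octenyl chain; C7 is exocyclic and has to be controlled on its own. Two isolated Z alkenes (C5=C6 and C14=C15) flank these centres. The molecule is fragile: the C7 acetate is β to the C9 ketone with an acidic C8–H between them, so base will expel the acetate and give the cross-conjugated dienone. The α-bromoenone is electrophilic and reducible, and the Z alkenes forbid free bromine and unselective hydrogenation late in the route. The hard parts are the oxygenated quaternary centre C12 in a defined absolute sense next to an epimerisable C8, and the order in which unsaturation, bromine and acetate are introduced. The plan rests on one feature: C8 is bonded to two carbons that can both be carbonyl carbons (C7 and C9) and is 1,5-related to C12 through C9–C10–C11. C8 can therefore be a diazo carbon between two acyl groups and C12 a silyl-ether methine, and closing C8–C12 by C–H insertion turns a chiral-pool secondary carbinol into the quaternary one.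

## Retrosynthetic reasoning

The acetate is put on last. The 7-acetoxy-9-ketone unit of 34 eliminates easily, so 34 is traced to the diol 33 by acylation of the secondary allylic hydroxyl; the tertiary C12 hydroxyl does not compete. Diol 33 comes from the bis-silyl ether 32 by fluoride cleavage of both Si–O bonds under non-basic conditions.

The C10–Br bond of 32 is cut next. Free bromine would attack the two Z alkenes, so the halogen is brought in as bromide: 32 is traced through the bromohydrin 31 to the epoxy ketone 30, and 30 to the enone 29 by nucleophilic epoxidation, which leaves isolated alkenes alone. The C10=C11 double bond of 29 is traced to the saturated ketone 27 through its kinetic silyl enol ether 28. Enolisation must go towards the unhindered C10, because an enolate at C8 would expel the C7 or the C12 silyloxy group.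

Both Z alkenes of 27 are taken back to the alkynes of 26, so that one semi-hydrogenation sets both geometries. The C7 silyl ether of 26 comes from the propargylic alcohol 25. The C7–H bond of 25 is cut to give the alkynyl ketone of 24, because an alkynyl ketone is an excellent substrate for catalyst-controlled transfer hydrogenation. The same step has to settle C8, which in 24 lies between two carbonyl groups and is mobile.

The key disconnection is C8–C12 of 24. Opening it gives the 2-diazo-1,3-diketone 23, in which C12 is a secondary silyl ether methine with the same spatial arrangement as in the target. The forward reaction must insert the C8 carbenoid into the C12–H bond with retention and with complete site selectivity. C8 must stand between two carbonyl groups, since a hydrogen on C7 would migrate to the carbenoid before insertion. The gain is large: the ring, the quaternary carbinol and the complete C20 skeleton arrive in one step.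

The diazo diketone 23 is cut at C7–C8. It comes from the diazo alcohol 22 by oxidation, and 22 from the diazoketone 15 and the alkynyl aldehyde 20 by an aldol-type addition of the metallated diazo carbon. The diazo group is thus in place before the second carbonyl is made. This avoids the parent alkynyl 1,3-diketone, which would close to a fused pyranone by oxa-Michael addition under the basic conditions of a diazo transfer. It also avoids adding an ester-bearing acetylide to an enolisable β-keto amide.

Diazoketone 15 is the acid 13 homologated by one diazo carbon (C8). Acid 13 is the silylated, ring-opened form of the lactone 10, and 10 is cut at C13–C14 into the epoxy ester 6 and hept-1-yne 7. The terminal epoxide carbon becomes C13, and the stereocentre, which is not touched, becomes C12. Epoxy ester 6 goes back through the tosylate 4, the alcohol 3 and the lactone acid 2 to L-glutamic acid 1, whose α-carbon supplies C12 with the required configuration.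

The aldehyde 20 is the oxidised form of the ester alcohol 19, made from the hydroxy acid 18. Acid 18 is cut at C6–C7 into hex-5-ynoic acid 16 and a one-carbon electrophile. The free acid is used because its carboxylate protects C1 while the acetylide is formed, which a methyl ester would not allow cleanly.

## Alternatives that were turned down

Alternative 1: The ring is opened at C10=C11. An acyclic diene with a vinyl group on C9 and a propenyl group on the quaternary C12, assembled by a Claisen rearrangement that makes C8–C12, is closed with the second-generation Grubbs catalyst (H2IMes)(PCy3)Cl2Ru=CHPh. The product is the cyclopentene A1, which has C9 as a triethylsilyl ether, C12 carrying a 4-methoxybenzyl ether and a silyloxyethyl arm, and C8 carrying a protected two-carbon C7–C6 arm.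
- For it: cyclopentene-forming metathesis is among the most dependable ring closures, and C10=C11 is in place at once, so no ketone desaturation is needed. The C8/C12 relationship is designed through a chair transition state and does not rest on equilibration. A1 has no side-chain alkenes, so C10 could be brominated with ordinary electrophilic bromine before the Z alkenes are made by Wittig reactions. On these three points it is stronger than the chosen route.
- Against it: A1 ends at C6 and C14, has C9 at the alcohol level and carries five protecting groups of four kinds. Two deprotection, oxidation and olefination cycles, oxidation at C9, removal of a tertiary benzylic ether and exchange of the C7 silyl group for acetate must follow. The rearrangement has to create an oxygen-bearing quaternary centre from a trisubstituted oxygenated alkene, and metathesis next to a fully substituted allylic carbon is slow.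
- Comparison: the chosen route closes the ring with the whole C20 skeleton attached, takes C12 from the chiral pool and needs one protecting group before the key step. It is far shorter.

Alternative 2: The C12–O bond is made on a preformed cyclopentene. A C6 carboxylic acid on the C8 arm attacks C12 of a C11=C12 alkene under I2 with NaHCO3, giving the cis-fused iodo γ-lactone A2 with C11–I, a 4-methoxybenzyl ether at C7 and a silyl ether at C9.
- For it: a five–five ring fusion can only be cis, so the C12 oxygen is delivered to the same face as the C8 arm. That is exactly the relationship of the target, and it is enforced by geometry. On this point it is stronger than the chosen route, which relies on the relative stability of the C8 epimers. The iodide also lets C10=C11 arise by elimination once C9 is a ketone, without a separate desaturation.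
- Against it: the step sets only C12. The cyclopentene acid already needs C7, C8 and C9 as three contiguous stereocentres, and its enantioselective synthesis is the real problem and is left unsolved. After the key step the lactone must be reduced and olefinated to add C1–C5, through an α-alkoxy aldehyde that can epimerise at C7. The octynyl group competes for iodine, and an oxidative benzyl-ether cleavage is needed late beside the alkenes.
- Comparison: the chosen route is more convergent, sets C7 by catalyst control on a complete skeleton and derives C12 in absolute terms from L-glutamic acid.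

Alternative 3: The ring is opened at C9–C10. An acyclic aldehyde (C9) with a terminal C10≡C11 alkyne on the quaternary C12 is cyclised by [Rh(dppe)]2(BF4)2 (cationic monovalent rhodium). The aldehyde C–H adds across the alkyne to give the 4-(triethylsilyloxy)cyclopent-2-enone A3, which already has the Z-octenyl arm and the silylated C1–C7 ynoate arm.
- For it: the enone is formed directly and atom-economically, only one alkyne remains to be reduced, and the steps after ring closure are fewer than in the chosen route. On post-cyclisation step count it is stronger.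
- Against it: the acyclic aldehyde has a second alkyne, C5≡C6, in the same 4-alkynal relationship to the formyl carbon through C8–C7, so two hydroacylations compete. The reacting alkyne is terminal and sits on a fully substituted carbon. The α-branched β-silyloxy aldehyde can epimerise at C8, eliminate and decarbonylate. Its three stereocentres, including an ethynyl-bearing tertiary carbinol, must all be set in open-chain form.
- Comparison: the chosen route offers a precursor from the chiral pool by reliable steps and a single possible 1,5 C–H site. Its price is a late desaturation and bromination.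

Key step: step 13

## Route

Step 1
Reactants: 1 L-glutamic acid
Product: 2 (S)-5-oxooxolane-2-carboxylic acid
Conditions: NaNO2, aq HCl, 0 °C → rt
Reagents that add atoms: none
Why: Diazotisation of the α-amine with carboxylate participation (double inversion, net retention) and closure by the γ-carboxyl gives the butyrolactone acid, a standard chiral-pool reaction; this carbon becomes C12.

Step 2
Reactants: 2 (S)-5-oxooxolane-2-carboxylic acid
Product: 3 (S)-5-(hydroxymethyl)oxolan-2-one
Conditions: BH3·SMe2, THF, 0 °C → rt; MeOH
Reagents that add atoms: none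
Why: Chemoselective borane reduction: the free carboxylic acid is reduced much faster than the lactone, and the stereocentre is not involved.

Step 3
Reactants: 3 (S)-5-(hydroxymethyl)oxolan-2-one
Product: 4 [(2S)-5-oxooxolan-2-yl]methyl 4-methylbenzenesulfonate
Conditions: TsCl, pyridine, CH2Cl2, 0 °C
Reagents that add atoms: 4-methylbenzenesulfonyl chloride, Cc1ccc(cc1)S(Cl)(=O)=O
Why: Sulfonylation of the primary alcohol turns it into a leaving group for the epoxide closure.

Step 4
Reactants: 4 [(2S)-5-oxooxolan-2-yl]methyl 4-methylbenzenesulfonate
Product: 6 methyl 3-[(2S)-oxiran-2-yl]propanoate, via ring-opened sodium alkoxide 5 (not isolated)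
Conditions: NaOMe, MeOH, 0 °C → rt
Reagents that add atoms: sodium methoxide, C[O-].[Na+]
Why: Methanolysis of the lactone frees the C4 alkoxide, which displaces the neighbouring primary tosylate (intramolecular Williamson closure); the C–O bond at the stereocentre is never broken, so the (S) configuration is kept.

Step 5
Reactants: 6 methyl 3-[(2S)-oxiran-2-yl]propanoate; 7 hept-1-yne
Product: 10 (5S)-5-(oct-2-yn-1-yl)oxolan-2-one, via lithium hept-1-yn-1-ide 8 (not isolated), via methyl (4S)-4-hydroxydodec-6-ynoate 9 (not isolated)
Conditions: 7, n-BuLi, THF, −78 °C; BF3·OEt2; then 6, −78 °C; aq NH4Cl; then p-TsOH (cat.), CH2Cl2, rt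
Reagents that add atoms: none
Why: Yamaguchi–Hirao alkynylation: the alkynyl trifluoroborate opens the BF3-activated epoxide at its CH2 terminus (SN2) and does not add to the ester at −78 °C; the γ-hydroxy ester is lactonised on purpose to a stable compound, and the stereocentre is untouched.

Step 6
Reactants: 10 (5S)-5-(oct-2-yn-1-yl)oxolan-2-one
Product: 13 (4S)-4-[(tert-butyldimethylsilyl)oxy]dodec-6-ynoic acid, via potassium hydroxy carboxylate 11 (not isolated), via bis-silyl derivative 12 (not isolated)
Conditions: KOH, MeOH/H2O, rt, evaporate; TBSCl, imidazole, DMF, rt; then AcOH/THF/H2O, rt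
Reagents that add atoms: potassium hydroxide, [K+].[OH-]; tert-butyl(chloro)dimethylsilane, CC(C)(C)[Si](C)(C)Cl
Why: Saponification, silylation of the carboxylate salt (which cannot relactonise) at both oxygens, and selective hydrolysis of the labile silyl ester are the usual way from a γ-lactone to a γ-silyloxy acid.

Step 7
Reactants: 13 (4S)-4-[(tert-butyldimethylsilyl)oxy]dodec-6-ynoic acid
Product: 15 (5S)-5-[(tert-butyldimethylsilyl)oxy]-1-diazotridec-7-yn-2-one, via mixed carbonic anhydride 14 (not isolated)
Conditions: i-BuOCOCl, N-methylmorpholine, THF, −15 °C; then CH2N2, Et2O, 0 °C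
Reagents that add atoms: diazomethane, C=[N+]=[N-]
Why: Acylation of diazomethane by a mixed anhydride (the first stage of an Arndt–Eistert sequence) gives the diazomethyl ketone under neutral conditions that spare the silyl ether; the new carbon is C8.

Step 8
Reactants: 16 hex-5-ynoic acid
Product: 18 7-hydroxyhept-5-ynoic acid, via dilithium alkynide carboxylate 17 (not isolated)
Conditions: LiN(iPr)2 (2.2 equiv), THF/DMPU, −78 → 0 °C; (CH2O)n, 0 °C → rt; aq HCl
Reagents that add atoms: formaldehyde (as paraformaldehyde), C=O
Why: The second equivalent of amide base removes the acetylenic hydrogen, far more acidic than the α-hydrogens of a carboxylate, and the acetylide adds to formaldehyde (hydroxymethylation of an alkynoic acid dianion); the carboxylate protects C1.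

Step 9
Reactants: 18 7-hydroxyhept-5-ynoic acid
Product: 19 methyl 7-hydroxyhept-5-ynoate
Conditions: MeOH, H2SO4 (cat.), rt
Reagents that add atoms: methanol, CO
Why: Fischer esterification; the primary propargylic alcohol is stable to catalytic acid in methanol.

Step 10
Reactants: 19 methyl 7-hydroxyhept-5-ynoate
Product: 20 methyl 7-oxohept-5-ynoate
Conditions: Dess–Martin periodinane, NaHCO3, CH2Cl2, 0 °C
Reagents that add atoms: none
Why: Buffered Dess–Martin oxidation of a propargylic alcohol to the alkynyl aldehyde, which is used at once because such aldehydes polymerise.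

Step 11
Reactants: 15 (5S)-5-[(tert-butyldimethylsilyl)oxy]-1-diazotridec-7-yn-2-one; 20 methyl 7-oxohept-5-ynoate
Product: 22 methyl (12S)-12-[(tert-butyldimethylsilyl)oxy]-8-diazo-7-hydroxy-9-oxoicosa-5,14-diynoate (both C7 epimers), via C-lithiated diazoketone 21 (not isolated)
Conditions: LiN(iPr)2, THF, −78 °C; then 20; AcOH, −78 °C
Reagents that add atoms: none
Why: Aldol-type addition of a metallated acyldiazomethane to an aldehyde forms C7–C8 by 1,2-addition at −78 °C, where the ester is inert; the C7 configuration is irrelevant because it is oxidised next.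

Step 12
Reactants: 22 methyl (12S)-12-[(tert-butyldimethylsilyl)oxy]-8-diazo-7-hydroxy-9-oxoicosa-5,14-diynoate
Product: 23 methyl (12S)-12-[(tert-butyldimethylsilyl)oxy]-8-diazo-7,9-dioxoicosa-5,14-diynoate
Conditions: Dess–Martin periodinane, NaHCO3, CH2Cl2, 0 °C → rt
Reagents that add atoms: none
Why: Oxidation of an α-diazo-β-hydroxy ketone to the 2-diazo-1,3-diketone with a hypervalent iodine reagent is established and leaves the diazo group intact; the base-sensitive diazo-free alkynyl diketone is never formed.

Step 13
Reactants: 23 methyl (12S)-12-[(tert-butyldimethylsilyl)oxy]-8-diazo-7,9-dioxoicosa-5,14-diynoate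
Product: 24 methyl (8R,12S)-12-[(tert-butyldimethylsilyl)oxy]-7,9-dioxoprosta-5,14-diyn-1-oate
Conditions: Rh2(OAc)4 (2 mol %), CH2Cl2, 40 °C, slow addition of 23
Reagents that add atoms: none
Why: Rh2(OAc)4 (divalent rhodium) is attacked by the diazo carbon of 23 and expels N2 to give an electrophilic carbenoid at C8 flanked by the C7 and C9 acyl groups. The carbenoid inserts into the C12–H bond in a concerted, asynchronous three-centre transition state in which hydride character develops at C12 and is stabilised by the silyloxy oxygen. The closest known reaction type is the dirhodium-catalysed intramolecular 1,5 C–H insertion of α-diazo-β-dicarbonyl compounds into ether-activated C–H bonds, which gives cyclopentanones. The one new ring, C8–C9–C10–C11–C12, closes by formation of C8–C12 through a five-membered cyclic array (1,5-insertion). C12 becomes quaternary with retention, because the C–C bond forms on the face from which the hydrogen leaves, so its configuration is that of L-glutamic acid 1. C8 is created as the methine of a β-diketone, is enolisable and should settle with the acyl group trans to the octynyl arm, its final fixing being left to step 14. Site selectivity is required and comes from the substrate: C11–H and C13–H would need four- and six-membered closures, the linear C5≡C6 unit keeps every C–H on the C7 side out of reach, and C12–H is the only tertiary, oxygen-activated bond. Attack of the ether oxygen on the carbenoid is disfavoured by the bulky tert-butyldimethylsilyl group.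

Step 14
Reactants: 24 methyl (8R,12S)-12-[(tert-butyldimethylsilyl)oxy]-7,9-dioxoprosta-5,14-diyn-1-oate
Product: 25 methyl (7R,8R,12S)-12-[(tert-butyldimethylsilyl)oxy]-7-hydroxy-9-oxoprosta-5,14-diyn-1-oate
Conditions: RuCl[(R,R)-TsDPEN](p-cymene) (3 mol %), HCO2H/Et3N (5:2), CH2Cl2, 0 °C → rt
Reagents that add atoms: none
Why: Noyori asymmetric transfer hydrogenation: the ruthenium hydride reduces the alkynyl ketone C7, far more reactive than the dialkyl ketone C9, through the keto tautomer, and the (R,R) ligand, which places the alkyne under the arene, should give (7R) (the same arrangement is called 7S once the alkyne is an alkene). C8 is fixed in the same step by dynamic kinetic resolution, the epimer with the C7 arm trans to the octynyl arm and cis to the smaller silyloxy group being the less hindered one.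

Step 15
Reactants: 25 methyl (7R,8R,12S)-12-[(tert-butyldimethylsilyl)oxy]-7-hydroxy-9-oxoprosta-5,14-diyn-1-oate
Product: 26 methyl (7R,8R,12S)-7,12-bis[(tert-butyldimethylsilyl)oxy]-9-oxoprosta-5,14-diyn-1-oate
Conditions: TBSOTf, 2,6-lutidine, CH2Cl2, −78 °C
Reagents that add atoms: tert-butyldimethylsilyl trifluoromethanesulfonate, CC(C)(C)[Si](C)(C)OS(=O)(=O)C(F)(F)F
Why: Silylation of the secondary propargylic alcohol with a silyl triflate and a hindered base blocks retro-aldol cleavage and lets the later enolisation use one equivalent of base.

Step 16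
Reactants: 26 methyl (7R,8R,12S)-7,12-bis[(tert-butyldimethylsilyl)oxy]-9-oxoprosta-5,14-diyn-1-oate
Product: 27 methyl (5Z,7S,8R,12S,14Z)-7,12-bis[(tert-butyldimethylsilyl)oxy]-9-oxoprosta-5,14-dien-1-oate
Conditions: H2 (1 atm), Pd/CaCO3 poisoned with Pb(OAc)2 (Lindlar catalyst), quinoline, EtOAc, rt
Reagents that add atoms: none
Why: Lindlar semi-hydrogenation: syn delivery of hydrogen to each internal alkyne on lead-poisoned palladium gives both Z alkenes, quinoline suppresses over-reduction, and ketone, ester and silyl ethers are inert.

Step 17
Reactants: 27 methyl (5Z,7S,8R,12S,14Z)-7,12-bis[(tert-butyldimethylsilyl)oxy]-9-oxoprosta-5,14-dien-1-oate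
Product: 29 methyl (5Z,7S,8R,12R,14Z)-7,12-bis[(tert-butyldimethylsilyl)oxy]-9-oxoprosta-5,10,14-trien-1-oate, via C9-trimethylsilyl enol ether 28 (not isolated)
Conditions: LiN(SiMe3)2, Me3SiCl, THF, −78 °C; then Pd(OAc)2, MeCN, rt
Reagents that add atoms: none
Why: Kinetic deprotonation with internal silyl quench takes the unhindered C10–H rather than the congested C8–H or the less acidic ester α-hydrogens, and Saegusa–Ito oxidation with Pd(OAc)2 (divalent palladium; palladium enolate, β-hydride elimination, release of zerovalent palladium) gives the C10=C11 enone. Avoiding the C8 enolate also avoids β-elimination of either silyloxy group; the C12 descriptor changes only because of priorities.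

Step 18
Reactants: 29 methyl (5Z,7S,8R,12R,14Z)-7,12-bis[(tert-butyldimethylsilyl)oxy]-9-oxoprosta-5,10,14-trien-1-oate
Product: 30 methyl (5Z,7S,8R,14Z)-7,12-bis[(tert-butyldimethylsilyl)oxy]-10,11-epoxy-9-oxoprosta-5,14-dien-1-oate (epoxide configuration not assigned, C12 unchanged)
Conditions: 30% aq H2O2, NaOH (0.2 equiv), MeOH, −20 °C
Reagents that add atoms: hydrogen peroxide, OO
Why: Weitz–Scheffer epoxidation: hydroperoxide adds conjugately at C11 and the enolate closes the epoxide, a reaction confined to the electron-poor enone, so the two Z alkenes are untouched. Methanol makes ester exchange degenerate, and the epoxide configuration is lost in the next step.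

Step 19
Reactants: 30 methyl (5Z,7S,8R,14Z)-7,12-bis[(tert-butyldimethylsilyl)oxy]-10,11-epoxy-9-oxoprosta-5,14-dien-1-oate
Product: 32 methyl (5Z,7S,8R,12S,14Z)-10-bromo-7,12-bis[(tert-butyldimethylsilyl)oxy]-9-oxoprosta-5,10,14-trien-1-oate, via bromohydrin 31 (not isolated)
Conditions: 48% aq HBr, THF, 0 °C → rt
Reagents that add atoms: hydrogen bromide, Br
Why: Bromide opens the protonated α,β-epoxy ketone at C10, the carbon α to the carbonyl where SN2 displacement is fast and which is not shielded by the quaternary C12, and the resulting α-bromo-β-hydroxy ketone loses water through its enol to give the 2-bromoenone. This is the known conversion of epoxy ketones into α-substituted enones, and it brings in bromine as a nucleophile, so the Z alkenes are not attacked.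

Step 20
Reactants: 32 methyl (5Z,7S,8R,12S,14Z)-10-bromo-7,12-bis[(tert-butyldimethylsilyl)oxy]-9-oxoprosta-5,10,14-trien-1-oate
Product: 33 methyl (5Z,7S,8R,12S,14Z)-10-bromo-7,12-dihydroxy-9-oxoprosta-5,10,14-trien-1-oate
Conditions: HF·pyridine, pyridine, THF, 0 °C → rt
Reagents that add atoms: none
Why: Fluoride cleavage of both Si–O bonds under buffered, weakly acidic conditions; basic fluoride is avoided because the β-hydroxy ketone would undergo retro-aldol cleavage or dehydration.

Step 21
Reactants: 33 methyl (5Z,7S,8R,12S,14Z)-10-bromo-7,12-dihydroxy-9-oxoprosta-5,10,14-trien-1-oate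
Product: 34 methyl (5Z,7S,8R,12S,14Z)-7-acetoxy-10-bromo-12-hydroxy-9-oxoprosta-5,10,14-trien-1-oate
Conditions: Ac2O, pyridine, CH2Cl2, 0 °C
Reagents that add atoms: acetic anhydride, CC(=O)OC(C)=O
Why: Selective acylation of the secondary allylic alcohol; the tertiary C12 alcohol is not acetylated without an acyl-transfer catalyst, and low temperature with a weak base limits loss of the new β-acetoxy group.

## Compound list

1 | L-glutamic acid | N[C@@H](CCC(=O)O)C(=O)O | starting material
2 | (S)-5-oxooxolane-2-carboxylic acid | OC(=O)[C@@H]1CCC(=O)O1 | intermediate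
3 | (S)-5-(hydroxymethyl)oxolan-2-one | OC[C@@H]1CCC(=O)O1 | intermediate
4 | [(2S)-5-oxooxolan-2-yl]methyl 4-methylbenzenesulfonate | Cc1ccc(cc1)S(=O)(=O)OC[C@@H]1CCC(=O)O1 | intermediate
5 | sodium alkoxide of methyl (4S)-4-hydroxy-5-(tosyloxy)pentanoate | COC(=O)CC[C@H]([O-])COS(=O)(=O)c1ccc(C)cc1.[Na+] | intermediate (not isolated)
6 | methyl 3-[(2S)-oxiran-2-yl]propanoate | COC(=O)CC[C@H]1CO1 | intermediate
7 | hept-1-yne | C#CCCCCC | starting material
8 | lithium hept-1-yn-1-ide | [Li+].[C-]#CCCCCC | intermediate (not isolated)
9 | methyl (4S)-4-hydroxydodec-6-ynoate | CCCCCC#CC[C@@H](O)CCC(=O)OC | intermediate (not isolated)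
10 | (5S)-5-(oct-2-yn-1-yl)oxolan-2-one | CCCCCC#CC[C@@H]1CCC(=O)O1 | intermediate
11 | potassium (4S)-4-hydroxydodec-6-ynoate | CCCCCC#CC[C@@H](O)CCC(=O)[O-].[K+] | intermediate (not isolated)
12 | tert-butyldimethylsilyl (4S)-4-[(tert-butyldimethylsilyl)oxy]dodec-6-ynoate | CCCCCC#CC[C@@H](O[Si](C)(C)C(C)(C)C)CCC(=O)O[Si](C)(C)C(C)(C)C | intermediate (not isolated)
13 | (4S)-4-[(tert-butyldimethylsilyl)oxy]dodec-6-ynoic acid | CCCCCC#CC[C@@H](O[Si](C)(C)C(C)(C)C)CCC(=O)O | intermediate
14 | isobutoxycarbonyl (4S)-4-[(tert-butyldimethylsilyl)oxy]dodec-6-ynoate (mixed carbonic anhydride) | CCCCCC#CC[C@@H](O[Si](C)(C)C(C)(C)C)CCC(=O)OC(=O)OCC(C)C | intermediate (not isolated)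
15 | (5S)-5-[(tert-butyldimethylsilyl)oxy]-1-diazotridec-7-yn-2-one | CCCCCC#CC[C@@H](O[Si](C)(C)C(C)(C)C)CCC(=O)C=[N+]=[N-] | intermediate
16 | hex-5-ynoic acid | C#CCCCC(=O)O | starting material
17 | dilithium salt of hex-5-ynoic acid (carboxylate and C6 alkynide) | [Li+].[Li+].[O-]C(=O)CCCC#[C-] | intermediate (not isolated)
18 | 7-hydroxyhept-5-ynoic acid | OCC#CCCCC(=O)O | intermediate
19 | methyl 7-hydroxyhept-5-ynoate | COC(=O)CCCC#CCO | intermediate
20 | methyl 7-oxohept-5-ynoate | COC(=O)CCCC#CC=O | intermediate
21 | lithium salt of 15 metallated at the diazo carbon | [Li+].CCCCCC#CC[C@@H](O[Si](C)(C)C(C)(C)C)CCC(=O)[C-]=[N+]=[N-] | intermediate (not isolated)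
22 | methyl (12S)-12-[(tert-butyldimethylsilyl)oxy]-8-diazo-7-hydroxy-9-oxoicosa-5,14-diynoate (C7 epimers) | CCCCCC#CC[C@@H](O[Si](C)(C)C(C)(C)C)CCC(=O)C(=[N+]=[N-])C(O)C#CCCCC(=O)OC | intermediate
23 | methyl (12S)-12-[(tert-butyldimethylsilyl)oxy]-8-diazo-7,9-dioxoicosa-5,14-diynoate | CCCCCC#CC[C@@H](O[Si](C)(C)C(C)(C)C)CCC(=O)C(=[N+]=[N-])C(=O)C#CCCCC(=O)OC | intermediate
24 | methyl (8R,12S)-12-[(tert-butyldimethylsilyl)oxy]-7,9-dioxoprosta-5,14-diyn-1-oate | CCCCCC#CC[C@@]1(O[Si](C)(C)C(C)(C)C)CCC(=O)[C@@H]1C(=O)C#CCCCC(=O)OC | intermediate
25 | methyl (7R,8R,12S)-12-[(tert-butyldimethylsilyl)oxy]-7-hydroxy-9-oxoprosta-5,14-diyn-1-oate | CCCCCC#CC[C@@]1(O[Si](C)(C)C(C)(C)C)CCC(=O)[C@@H]1[C@@H](O)C#CCCCC(=O)OC | intermediate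
26 | methyl (7R,8R,12S)-7,12-bis[(tert-butyldimethylsilyl)oxy]-9-oxoprosta-5,14-diyn-1-oate | CCCCCC#CC[C@@]1(O[Si](C)(C)C(C)(C)C)CCC(=O)[C@@H]1[C@@H](O[Si](C)(C)C(C)(C)C)C#CCCCC(=O)OC | intermediate
27 | methyl (5Z,7S,8R,12S,14Z)-7,12-bis[(tert-butyldimethylsilyl)oxy]-9-oxoprosta-5,14-dien-1-oate | CCCCC/C=C\C[C@@]1(O[Si](C)(C)C(C)(C)C)CCC(=O)[C@@H]1[C@@H](O[Si](C)(C)C(C)(C)C)/C=C\CCCC(=O)OC | intermediate
28 | methyl (5Z,7S,8R,12R,14Z)-7,12-bis[(tert-butyldimethylsilyl)oxy]-9-[(trimethylsilyl)oxy]prosta-5,9,14-trien-1-oate | CCCCC/C=C\C[C@@]1(O[Si](C)(C)C(C)(C)C)CC=C(O[Si](C)(C)C)[C@@H]1[C@@H](O[Si](C)(C)C(C)(C)C)/C=C\CCCC(=O)OC | intermediate (not isolated)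
29 | methyl (5Z,7S,8R,12R,14Z)-7,12-bis[(tert-butyldimethylsilyl)oxy]-9-oxoprosta-5,10,14-trien-1-oate | CCCCC/C=C\C[C@@]1(O[Si](C)(C)C(C)(C)C)C=CC(=O)[C@@H]1[C@@H](O[Si](C)(C)C(C)(C)C)/C=C\CCCC(=O)OC | intermediate
30 | methyl (5Z,7S,8R,14Z)-7,12-bis[(tert-butyldimethylsilyl)oxy]-10,11-epoxy-9-oxoprosta-5,14-dien-1-oate (epoxide configuration not assigned) | CCCCC/C=C\C[C@@]1(O[Si](C)(C)C(C)(C)C)C2OC2C(=O)[C@@H]1[C@@H](O[Si](C)(C)C(C)(C)C)/C=C\CCCC(=O)OC | intermediate
31 | methyl (5Z,7S,8R,14Z)-10-bromo-7,12-bis[(tert-butyldimethylsilyl)oxy]-11-hydroxy-9-oxoprosta-5,14-dien-1-oate (C10 and C11 not assigned) | CCCCC/C=C\C[C@@]1(O[Si](C)(C)C(C)(C)C)C(O)C(Br)C(=O)[C@@H]1[C@@H](O[Si](C)(C)C(C)(C)C)/C=C\CCCC(=O)OC | intermediate (not isolated)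
32 | methyl (5Z,7S,8R,12S,14Z)-10-bromo-7,12-bis[(tert-butyldimethylsilyl)oxy]-9-oxoprosta-5,10,14-trien-1-oate | CCCCC/C=C\C[C@@]1(O[Si](C)(C)C(C)(C)C)C=C(Br)C(=O)[C@@H]1[C@@H](O[Si](C)(C)C(C)(C)C)/C=C\CCCC(=O)OC | intermediate
33 | methyl (5Z,7S,8R,12S,14Z)-10-bromo-7,12-dihydroxy-9-oxoprosta-5,10,14-trien-1-oate | CCCCC/C=C\C[C@@]1(O)C=C(Br)C(=O)[C@@H]1[C@@H](O)/C=C\CCCC(=O)OC | intermediate
34 | methyl (5Z,7S,8R,12S,14Z)-7-acetoxy-10-bromo-12-hydroxy-9-oxoprosta-5,10,14-trien-1-oate | CCCCC/C=C\C[C@@]1(O)C=C(Br)C(=O)[C@@H]1[C@H](/C=C\CCCC(=O)OC)OC(C)=O | target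

## Step count and risks

Total: 21 steps. Longest linear sequence: 18 steps (steps 1–7 and 11–21, from 1); steps 8–10 make the aldehyde 20 separately.

Least certain steps:

**Step 13 (key step).**
- Risk: nitrogen loss from the doubly acyl-substituted diazo compound may be slow. The carbenoid may be diverted by hydride abstraction from the ether methine, by attack of the silyl ether oxygen or by Wolff-type rearrangement. The alkynyl β-diketone product may lose silanol by β-elimination or close to a fused pyranone while it forms.
- Fallback: the insertion is run one stage earlier, on the mono-acyl diazoketone 15, and the C7–C8 bond is made after the ring exists. Rh2(OAc)4 in CH2Cl2 should convert 15 into (S)-3-[(tert-butyldimethylsilyl)oxy]-3-(oct-2-yn-1-yl)cyclopentan-1-one F1 by the same 1,5-insertion. Kinetic silyl enol ether formation and Pd(OAc)2 give (S)-4-[(tert-butyldimethylsilyl)oxy]-4-(oct-2-yn-1-yl)cyclopent-2-en-1-one F2. Its only enolisable position is C8, and this enolate cannot expel the silyloxy group without forming a cyclopentadienone. LiN(iPr)2 followed by aldehyde 20 gives the α′-aldol product methyl (7R,8R,12R)-12-[(tert-butyldimethylsilyl)oxy]-7-hydroxy-9-oxoprosta-10-en-5,14-diyn-1-oate F3; C7 selectivity would have to be secured by the enolate counter-ion. Lindlar semi-hydrogenation gives methyl (5Z,7S,8R,12R,14Z)-12-[(tert-butyldimethylsilyl)oxy]-7-hydroxy-9-oxoprosta-5,10,14-trien-1-oate F4, and silylation with TBSOTf brings the route back at 29.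

**Step 14.**
- Risk: the acidic, enolised diketone may inhibit the catalyst, hydride may go to C9, the amine may trigger pyranone closure, and the dynamic resolution may give poor facial selection at C7 or the wrong C8 epimer.
- Fallback: from 24, stoichiometric reagent control with (R)-Alpine-borane (B-isopinocampheyl-9-borabicyclo[3.3.1]nonane from (+)-α-pinene, Midland reduction) in THF at rt. It reduces alkynyl ketones selectively through a cyclic hydride transfer under neutral, amine-free conditions and returns to the route at 25.

**Step 18.**
- Risk: alkaline peroxide may enolise C8, which would expel the C7 silyloxy group, epimerise C8 or hydrolyse the ester.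
- Fallback: the bromine is introduced before the Z alkenes exist, so that ordinary electrophilic bromination can be used. From 26, kinetic silyl enol ether formation and Pd(OAc)2 give methyl (7R,8R,12R)-7,12-bis[(tert-butyldimethylsilyl)oxy]-9-oxoprosta-10-en-5,14-diyn-1-oate F5. Br2 in CH2Cl2 at −78 °C followed by Et3N (addition and dehydrobromination; alkynes react far more slowly than alkenes) gives methyl (7R,8R,12S)-10-bromo-7,12-bis[(tert-butyldimethylsilyl)oxy]-9-oxoprosta-10-en-5,14-diyn-1-oate F6. Lindlar semi-hydrogenation then rejoins the route at 32, with debromination to be watched.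

**Step 19.**
- Risk: the bromohydrin may not dehydrate fully, and the strong acid may remove the allylic C7 silyl ether and substitute it by bromide.
- Fallback: from 30, the epoxide is opened with MgBr2·OEt2 in Et2O (neutral Lewis-acid delivery of bromide to C10) and the bromohydrin 31 is isolated. It is dehydrated with the Burgess reagent by syn elimination, which is possible because anti opening leaves C10–H syn to the C11 hydroxyl. The route is rejoined at 32.

**Step 21.**
- Risk: base may eliminate the new β-acetoxy group across C7–C8 to the cross-conjugated dienone, and the acetyl group may migrate to the cis-disposed C12 hydroxyl.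
- Fallback: the order of the last operations is changed so that no base and no free tertiary alcohol are present during acylation. From 32, brief treatment with HF·pyridine in pyridine at 0 °C removes only the less hindered secondary silyl ether and gives methyl (5Z,7S,8R,12S,14Z)-10-bromo-12-[(tert-butyldimethylsilyl)oxy]-7-hydroxy-9-oxoprosta-5,10,14-trien-1-oate F7. Ac2O with Sc(OTf)3 (cat.) in MeCN at −20 °C gives methyl (5Z,7S,8R,12S,14Z)-7-acetoxy-10-bromo-12-[(tert-butyldimethylsilyl)oxy]-9-oxoprosta-5,10,14-trien-1-oate F8. Aqueous HF in MeCN then removes the tertiary silyl ether and gives 34.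

## Further compounds

F1 | step 13 | (S)-3-[(tert-butyldimethylsilyl)oxy]-3-(oct-2-yn-1-yl)cyclopentan-1-one | CCCCCC#CC[C@@]1(O[Si](C)(C)C(C)(C)C)CCC(=O)C1
F2 | step 13 | (S)-4-[(tert-butyldimethylsilyl)oxy]-4-(oct-2-yn-1-yl)cyclopent-2-en-1-one | CCCCCC#CC[C@@]1(O[Si](C)(C)C(C)(C)C)C=CC(=O)C1
F3 | step 13 | methyl (7R,8R,12R)-12-[(tert-butyldimethylsilyl)oxy]-7-hydroxy-9-oxoprosta-10-en-5,14-diyn-1-oate | CCCCCC#CC[C@@]1(O[Si](C)(C)C(C)(C)C)C=CC(=O)[C@@H]1[C@@H](O)C#CCCCC(=O)OC
F4 | step 13 | methyl (5Z,7S,8R,12R,14Z)-12-[(tert-butyldimethylsilyl)oxy]-7-hydroxy-9-oxoprosta-5,10,14-trien-1-oate | CCCCC/C=C\C[C@@]1(O[Si](C)(C)C(C)(C)C)C=CC(=O)[C@@H]1[C@@H](O)/C=C\CCCC(=O)OC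
F0 | step 14 | none | none
F5 | step 18 | methyl (7R,8R,12R)-7,12-bis[(tert-butyldimethylsilyl)oxy]-9-oxoprosta-10-en-5,14-diyn-1-oate | CCCCCC#CC[C@@]1(O[Si](C)(C)C(C)(C)C)C=CC(=O)[C@@H]1[C@@H](O[Si](C)(C)C(C)(C)C)C#CCCCC(=O)OC
F6 | step 18 | methyl (7R,8R,12S)-10-bromo-7,12-bis[(tert-butyldimethylsilyl)oxy]-9-oxoprosta-10-en-5,14-diyn-1-oate | CCCCCC#CC[C@@]1(O[Si](C)(C)C(C)(C)C)C=C(Br)C(=O)[C@@H]1[C@@H](O[Si](C)(C)C(C)(C)C)C#CCCCC(=O)OC
F0 | step 19 | none | none
F7 | step 21 | methyl (5Z,7S,8R,12S,14Z)-10-bromo-12-[(tert-butyldimethylsilyl)oxy]-7-hydroxy-9-oxoprosta-5,10,14-trien-1-oate | CCCCC/C=C\C[C@@]1(O[Si](C)(C)C(C)(C)C)C=C(Br)C(=O)[C@@H]1[C@@H](O)/C=C\CCCC(=O)OC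
F8 | step 21 | methyl (5Z,7S,8R,12S,14Z)-7-acetoxy-10-bromo-12-[(tert-butyldimethylsilyl)oxy]-9-oxoprosta-5,10,14-trien-1-oate | CCCCC/C=C\C[C@@]1(O[Si](C)(C)C(C)(C)C)C=C(Br)C(=O)[C@@H]1[C@H](/C=C\CCCC(=O)OC)OC(C)=O
A1 | alternative 1 | 3-(triethylsilyloxy)cyclopentene core with protected C6 and C14 termini (C12: 4-methoxybenzyl ether and 2-(tert-butyldiphenylsilyloxy)ethyl; C8: 1-(tert-butyldimethylsilyloxy)-2-(4-methoxybenzyloxy)ethyl) | CC(C)(C)[Si](c1ccccc1)(c1ccccc1)OCC[C@@]1(OCc2ccc(OC)cc2)C=C[C@@H](O[Si](CC)(CC)CC)[C@@H]1[C@@H](O[Si](C)(C)C(C)(C)C)COCc1ccc(OC)cc1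
A2 | alternative 2 | cis-fused iodo γ-lactone, 6-iodo-6a-(oct-2-ynyl)-3-(4-methoxybenzyloxy)-4-(tert-butyldimethylsilyloxy)hexahydrocyclopenta[b]furan-2-one | CCCCCC#CC[C@]12OC(=O)[C@H](OCc3ccc(OC)cc3)[C@H]1[C@H](O[Si](C)(C)C(C)(C)C)C[C@@H]2I
A3 | alternative 3 | 4-(triethylsilyloxy)cyclopent-2-enone carrying the Z-octenyl arm on C12 and the silylated C1–C7 ynoate arm on C8 | CCCCC/C=C\C[C@@]1(O[Si](CC)(CC)CC)C=CC(=O)[C@@H]1[C@H](C#CCCCC(=O)OC)O[Si](C)(C)C(C)(C)C
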